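**Retrosynthetic overview**
1. Ester C–O bond: target 20 ⇒ linoleoyl chloride 19 + monocyclic diterpenol 18.
2. C8–C9 bond of 18: lithiated (S)-α-cyclogeranyl phenyl sulfone 11 + (2E,6E)-8-bromogeranyl acetate 14 (from geranyl acetate 12); the sulfone is then removed reductively.
3. Sulfone 11 ⇐ (S)-α-cyclogeraniol 8 ⇐ Still–Wittig [2,3] shift (1,3-chirality transfer) of the stannylmethyl ether 5 of (R)-2,4,4-trimethylcyclohex-2-en-1-ol 2.
4. Alcohol 2 ⇐ CBS reduction of enone 1, the only source of absolute configuration.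
5. Ring order: the single cyclohexene ring is bought with 1; no ring is formed in the route.

Assumption: 2,4,4-trimethylcyclohex-2-en-1-one, tributyl(iodomethyl)stannane, geranyl acetate and linoleoyl chloride are taken as catalogue compounds.

**Route**

Step 1
Reactants: 1 2,4,4-trimethylcyclohex-2-en-1-one
Product: 2 (1R)-2,4,4-trimethylcyclohex-2-en-1-ol
Conditions: (S)-2-methyl-CBS-oxazaborolidine (10 mol %), BH3·SMe2 (0.7 equiv), THF, −20 °C; MeOH quench
Reagents that add atoms: none
Why: Corey–Bakshi–Shibata reduction, in which the α-methylvinyl arm acts as the large group, so the (S)-catalyst gives the (R)-carbinol by the same mnemonic that gives (R)-1-phenylethanol from acetophenone.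

Step 2
Reactants: 2 (1R)-2,4,4-trimethylcyclohex-2-en-1-ol; 3 tributyl(iodomethyl)stannane
Product: 5 tributyl({[(1R)-2,4,4-trimethylcyclohex-2-en-1-yl]oxy}methyl)stannane, via potassium alkoxide 4 (not isolated)
Conditions: KH, THF, 0 °C; then 3, 0 °C → rt
Reagents that add atoms: tributyl(iodomethyl)stannane (3), CCCC[Sn](CCCC)(CCCC)CI
Why: Williamson etherification of the potassium alkoxide with the SN2-reactive α-stannyl iodide, leaving the carbinol centre untouched.

Step 3
Reactants: 5 tributyl({[(1R)-2,4,4-trimethylcyclohex-2-en-1-yl]oxy}methyl)stannane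
Product: 8 [(1S)-2,6,6-trimethylcyclohex-2-en-1-yl]methanol ((S)-α-cyclogeraniol), via alkoxymethyllithium 6 (not isolated), via lithium alkoxide 7 (not isolated)
Conditions: n-BuLi (1.5 equiv), THF, −78 → 0 °C; then H2O
Reagents that add atoms: none
Why: Tin–lithium exchange triggers the Still–Wittig [2,3]-sigmatropic rearrangement, which delivers the CH2O carbon suprafacially to C3 on the face the oxygen occupied, so the (R)-carbinol configuration becomes the (S)-ring methine as the alkene moves to C1=C2.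

Step 4
Reactants: 8 [(1S)-2,6,6-trimethylcyclohex-2-en-1-yl]methanol
Product: 9 phenyl {[(1S)-2,6,6-trimethylcyclohex-2-en-1-yl]methyl} sulfide
Conditions: PhSSPh (1.5 equiv), n-Bu3P (1.5 equiv), pyridine, 60 °C
Reagents that add atoms: diphenyl disulfide, c1ccc(SSc2ccccc2)cc1
Why: Hata thioetherification, in which thiophenoxide displaces the alkoxyphosphonium by SN2 at the CH2 group, one carbon away from the stereocentre.

Step 5
Reactants: 9 phenyl {[(1S)-2,6,6-trimethylcyclohex-2-en-1-yl]methyl} sulfide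
Product: 11 {[(1S)-2,6,6-trimethylcyclohex-2-en-1-yl]methyl}sulfonylbenzene, via sulfoxide 10 (not isolated)
Conditions: (NH4)6Mo7O24·4H2O (5 mol %), 30% aq. H2O2 (3 equiv), EtOH, 0 °C → rt
Reagents that add atoms: hydrogen peroxide, OO
Why: Molybdate-catalysed peroxide oxidation of sulfur is much faster than epoxidation of the trisubstituted ring alkene, so the sulfide is taken cleanly to the sulfone.

Step 6
Reactants: 12 geranyl acetate ((2E)-3,7-dimethylocta-2,6-dien-1-yl acetate)
Product: 13 (2E,6E)-8-hydroxy-3,7-dimethylocta-2,6-dien-1-yl acetate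
Conditions: SeO2 (cat.), t-BuOOH, salicylic acid (cat.), CH2Cl2, rt
Reagents that add atoms: tert-butyl hydroperoxide, CC(C)(C)OO (oxygen relayed by SeO2, O=[Se]=O)
Why: Sharpless–Umbreit allylic oxidation (ene reaction then [2,3] shift) hydroxylates the (E)-methyl of the electron-rich terminal alkene, the 2,3-alkene being deactivated by its allylic acetate.

Step 7
Reactants: 13 (2E,6E)-8-hydroxy-3,7-dimethylocta-2,6-dien-1-yl acetate
Product: 14 (2E,6E)-8-bromo-3,7-dimethylocta-2,6-dien-1-yl acetate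
Conditions: CBr4, PPh3, CH2Cl2, 0 °C
Reagents that add atoms: tetrabromomethane, BrC(Br)(Br)Br
Why: Appel reaction, in which bromide displaces the primary allylic alkoxyphosphonium by SN2 without allylic shift or loss of E geometry.

Step 8
Reactants: 11 {[(1S)-2,6,6-trimethylcyclohex-2-en-1-yl]methyl}sulfonylbenzene; 14 (2E,6E)-8-bromo-3,7-dimethylocta-2,6-dien-1-yl acetate
Product: 16 (2E,6E)-9-(benzenesulfonyl)-3,7-dimethyl-9-[(1S)-2,6,6-trimethylcyclohex-2-en-1-yl]nona-2,6-dien-1-yl acetate, via lithiated sulfone 15 (not isolated)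
Conditions: n-BuLi (1.05 equiv), THF/HMPA, −78 °C; then 14, −78 → −40 °C
Reagents that add atoms: bromide 14, CC(=O)OC/C=C(\C)CC/C=C(\C)CBr
Why: Alkylation of an α-sulfonyl carbanion (Julia-type sulfone coupling) by SN2 on the primary allylic bromide outpaces attack on the acetate at −78 °C; the new sulfone-bearing centre forms as an epimer mixture that is erased in step 9, and the ring methine is not deprotonated.

Step 9
Reactants: 16 (2E,6E)-9-(benzenesulfonyl)-3,7-dimethyl-9-[(1S)-2,6,6-trimethylcyclohex-2-en-1-yl]nona-2,6-dien-1-yl acetate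
Product: 18 (2E,6E)-3,7-dimethyl-9-[(1S)-2,6,6-trimethylcyclohex-2-en-1-yl]nona-2,6-dien-1-ol, via acetate 17 (not isolated)
Conditions: 6% Na(Hg), Na2HPO4, MeOH/THF, −20 → 0 °C; then K2CO3, MeOH, rt
Reagents that add atoms: none
Why: Reductive desulfonylation by electron transfer from sodium amalgam cleaves the non-allylic C–S bond without moving either alkene, and the acetate is then removed in the same pot by base-catalysed transesterification.

Step 10
Reactants: 18 (2E,6E)-3,7-dimethyl-9-[(1S)-2,6,6-trimethylcyclohex-2-en-1-yl]nona-2,6-dien-1-ol; 19 linoleoyl chloride ((9Z,12Z)-octadeca-9,12-dienoyl chloride)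
Product: 20 (2E,6E)-3,7-dimethyl-9-[(1S)-2,6,6-trimethylcyclohex-2-en-1-yl]nona-2,6-dien-1-yl (9Z,12Z)-octadeca-9,12-dienoate
Conditions: pyridine (2 equiv), DMAP (cat.), CH2Cl2, 0 °C → rt
Reagents that add atoms: linoleoyl chloride (19), CCCCC/C=C\C/C=C\CCCCCCCC(=O)Cl
Why: DMAP-catalysed acylation of the primary allylic alcohol by the acid chloride occurs at oxygen without allylic shift and without isomerising the skipped Z,Z-diene.

**Compound list**

1 | 2,4,4-trimethylcyclohex-2-en-1-one | CC1=CC(C)(C)CCC1=O | starting material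
2 | (1R)-2,4,4-trimethylcyclohex-2-en-1-ol | O[C@@H]1CCC(C)(C)C=C1C | intermediate
3 | tributyl(iodomethyl)stannane | CCCC[Sn](CCCC)(CCCC)CI | starting material
4 | potassium (1R)-2,4,4-trimethylcyclohex-2-en-1-olate | [K+].[O-][C@@H]1CCC(C)(C)C=C1C | intermediate (not isolated)
5 | tributyl({[(1R)-2,4,4-trimethylcyclohex-2-en-1-yl]oxy}methyl)stannane | CCCC[Sn](CCCC)(CCCC)CO[C@@H]1CCC(C)(C)C=C1C | intermediate
6 | ({[(1R)-2,4,4-trimethylcyclohex-2-en-1-yl]oxy}methyl)lithium | [Li]CO[C@@H]1CCC(C)(C)C=C1C | intermediate (not isolated)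
7 | lithium [(1S)-2,6,6-trimethylcyclohex-2-en-1-yl]methanolate | [Li+].[O-]C[C@@H]1C(C)=CCCC1(C)C | intermediate (not isolated)
8 | [(1S)-2,6,6-trimethylcyclohex-2-en-1-yl]methanol, (S)-α-cyclogeraniol | OC[C@@H]1C(C)=CCCC1(C)C | intermediate
9 | phenyl {[(1S)-2,6,6-trimethylcyclohex-2-en-1-yl]methyl} sulfide | c1ccccc1SC[C@@H]1C(C)=CCCC1(C)C | intermediate
10 | phenyl {[(1S)-2,6,6-trimethylcyclohex-2-en-1-yl]methyl} sulfoxide (both sulfur epimers) | O=S(C[C@@H]1C(C)=CCCC1(C)C)c1ccccc1 | intermediate (not isolated)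
11 | {[(1S)-2,6,6-trimethylcyclohex-2-en-1-yl]methyl}sulfonylbenzene, (S)-α-cyclogeranyl phenyl sulfone | O=S(=O)(C[C@@H]1C(C)=CCCC1(C)C)c1ccccc1 | intermediate
12 | geranyl acetate, (2E)-3,7-dimethylocta-2,6-dien-1-yl acetate | CC(=O)OC/C=C(\C)CCC=C(C)C | starting material
13 | (2E,6E)-8-hydroxy-3,7-dimethylocta-2,6-dien-1-yl acetate | CC(=O)OC/C=C(\C)CC/C=C(\C)CO | intermediate
14 | (2E,6E)-8-bromo-3,7-dimethylocta-2,6-dien-1-yl acetate | CC(=O)OC/C=C(\C)CC/C=C(\C)CBr | intermediate
15 | lithiated sulfone 11, [(benzenesulfonyl){(1S)-2,6,6-trimethylcyclohex-2-en-1-yl}methyl]lithium | [Li]C([C@@H]1C(C)=CCCC1(C)C)S(=O)(=O)c1ccccc1 | intermediate (not isolated)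
16 | (2E,6E)-9-(benzenesulfonyl)-3,7-dimethyl-9-[(1S)-2,6,6-trimethylcyclohex-2-en-1-yl]nona-2,6-dien-1-yl acetate (both C9 epimers) | CC(=O)OC/C=C(\C)CC/C=C(\C)CC([C@@H]1C(C)=CCCC1(C)C)S(=O)(=O)c1ccccc1 | intermediate
17 | (2E,6E)-3,7-dimethyl-9-[(1S)-2,6,6-trimethylcyclohex-2-en-1-yl]nona-2,6-dien-1-yl acetate | CC(=O)OC/C=C(\C)CC/C=C(\C)CC[C@@H]1C(C)=CCCC1(C)C | intermediate (not isolated)
18 | (2E,6E)-3,7-dimethyl-9-[(1S)-2,6,6-trimethylcyclohex-2-en-1-yl]nona-2,6-dien-1-ol | OC/C=C(\C)CC/C=C(\C)CC[C@@H]1C(C)=CCCC1(C)C | intermediate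
19 | linoleoyl chloride, (9Z,12Z)-octadeca-9,12-dienoyl chloride | CCCCC/C=C\C/C=C\CCCCCCCC(=O)Cl | starting material
20 | (2E,6E)-3,7-dimethyl-9-[(1S)-2,6,6-trimethylcyclohex-2-en-1-yl]nona-2,6-dien-1-yl (9Z,12Z)-octadeca-9,12-dienoate | CCCCC/C=C\C/C=C\CCCCCCCC(=O)OC/C=C(\C)CC/C=C(\C)CC[C@@H]1C(C)=CCCC1(C)C | target

**Totals**

Total step count: 10. Longest linear sequence: 8 (steps 1, 2, 3, 4, 5, 8, 9, 10); steps 6 and 7 make the side-chain fragment. The ring methine set in step 3 is not touched afterwards, so the enantiomeric purity of 2 carries through to 20.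

**Steps most likely to fail, with fallbacks**

Step 3 (Still–Wittig shift onto a carbon next to the gem-dimethyl group; a [1,2] shift or simple protonation of 6 may compete). The fallback sets out from 2 and comes back at 9, using a [3,3] shift and a radical decarboxylation in place of the [2,3] shift. Johnson–Claisen rearrangement of 2 (triethyl orthoacetate, cat. propionic acid, 140 °C, ethanol distilled off) gives ethyl [(1S)-2,6,6-trimethylcyclohex-2-en-1-yl]acetate F4 with the same suprafacial transfer of chirality. Saponification (LiOH, THF/MeOH/H2O) gives [(1S)-2,6,6-trimethylcyclohex-2-en-1-yl]acetic acid F5. Coupling with 1-hydroxypyridine-2(1H)-thione (DCC, DMAP, CH2Cl2, dark) gives the Barton ester 2-thioxopyridin-1(2H)-yl [(1S)-2,6,6-trimethylcyclohex-2-en-1-yl]acetate F6. Irradiation (tungsten lamp) with a large excess of PhSSPh expels CO2 and traps the primary radical as sulfide 9; the radical is not at the stereocentre.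

Step 8 (hindered sulfone carbanion; possible attack on the acetate or sluggish alkylation). The fallback sets out from 8 and comes back at 17, replacing sulfone chemistry by a copper-catalysed Grignard allylation. Iodination of 8 (I2, PPh3, imidazole, CH2Cl2) gives (6S)-6-(iodomethyl)-1,5,5-trimethylcyclohex-1-ene F7. Iodine–lithium exchange (t-BuLi, 2.1 equiv, Et2O/pentane, −78 °C) gives {[(1S)-2,6,6-trimethylcyclohex-2-en-1-yl]methyl}lithium F8. Transmetalation with MgBr2·OEt2 gives bromo{[(1S)-2,6,6-trimethylcyclohex-2-en-1-yl]methyl}magnesium F9. Coupling of F9 with bromide 14 (Li2CuCl4, 3 mol %, THF, −78 → −20 °C) substitutes at the primary allylic carbon and gives acetate 17, which K2CO3/MeOH converts to 18 as in step 9. This bypasses steps 4, 5 and 8.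

Step 1 (the enantioselectivity of the CBS reduction on this particular enone is assumed from the model, not known). The fallback sets out from 1 and comes back at 2, using kinetic resolution in place of asymmetric reduction. Luche reduction (NaBH4, CeCl3·7H2O, MeOH, 0 °C) gives racemic 2,4,4-trimethylcyclohex-2-en-1-ol F1. Lipase-catalysed acylation (Candida antarctica lipase B, vinyl acetate, hexane, rt, stopped near 50% conversion) acetylates the (R)-enantiomer preferentially (Kazlauskas rule) to (1R)-2,4,4-trimethylcyclohex-2-en-1-yl acetate F2. F2 is separated by chromatography from unreacted (1S)-2,4,4-trimethylcyclohex-2-en-1-ol F3, which MnO2 returns to 1. Methanolysis of F2 (K2CO3, MeOH) gives 2.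

**Further compounds**

F1 | step 1 | racemic 2,4,4-trimethylcyclohex-2-en-1-ol | OC1CCC(C)(C)C=C1C
F2 | step 1 | (1R)-2,4,4-trimethylcyclohex-2-en-1-yl acetate | CC(=O)O[C@@H]1CCC(C)(C)C=C1C
F3 | step 1 | (1S)-2,4,4-trimethylcyclohex-2-en-1-ol | O[C@H]1CCC(C)(C)C=C1C
F4 | step 3 | ethyl [(1S)-2,6,6-trimethylcyclohex-2-en-1-yl]acetate | CCOC(=O)C[C@@H]1C(C)=CCCC1(C)C
F5 | step 3 | [(1S)-2,6,6-trimethylcyclohex-2-en-1-yl]acetic acid | OC(=O)C[C@@H]1C(C)=CCCC1(C)C
F6 | step 3 | 2-thioxopyridin-1(2H)-yl [(1S)-2,6,6-trimethylcyclohex-2-en-1-yl]acetate | S=c1ccccn1OC(=O)C[C@@H]1C(C)=CCCC1(C)C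
F7 | step 8 | (6S)-6-(iodomethyl)-1,5,5-trimethylcyclohex-1-ene | IC[C@@H]1C(C)=CCCC1(C)C
F8 | step 8 | {[(1S)-2,6,6-trimethylcyclohex-2-en-1-yl]methyl}lithium | [Li]C[C@@H]1C(C)=CCCC1(C)C
F9 | step 8 | bromo{[(1S)-2,6,6-trimethylcyclohex-2-en-1-yl]methyl}magnesium | Br[Mg]C[C@@H]1C(C)=CCCC1(C)C
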